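The product here is the chain, and its average length is the monomer in chains divided by the chains begun, living or dead.

common to all: free monomer 0.80 M

| run | pre-initiator | impurity | remark | time |
|---|---|---|---|---|
| midnight | 8 mM | 1.1 mM | run made earlier |  |
| Wednesday's | 8.0 mM | 1.7 mM |  | 40 min |
| Friday's | 12 mM | 1.7 mM |  | 40 min |

midnight run (percent of the free monomer charged)

| time / min | monomer in chains / % | free monomer / % |
|---|---|---|
| 1.00 | 0.6 | 100.1 |
| 2.50 | 0.6 | 100.3 |
| 5.00 | 3.4 | 96.5 |
| 8.00 | 12.0 | 88.1 |
| 10.0 | 20.8 | 79.6 |
| 15.0 | 47.0 | 53.1 |

(scatter of a reading: 0.5 percentage points)

- which of the two ends with the longer chains by the average number of monomer units in a chain (chains begun, living or dead) ("neither" if they lie within 10%) (Wednesday's / Friday's / neither)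
- average number of monomer units in a chain (chains begun, living or dead) at the end, Wednesday's
- average number of monomer units in a chain (chains begun, living or dead) at the end, Friday's

- the average divides the monomer in chains by the number of chains begun, living and dead together
- the earlier runs do not show the number of chains; that part of a forecast is a guess
- no earlier run changes the charge of pre-initiator; that part of a forecast is a guess
- no earlier run changes the charge of impurity; that part of a forecast is a guess

Follow one molecule of pre-initiator. It turns into an active form, and that form meets either impurity, which I assume destroys it, or free monomer, which starts a chain. The bench rule says one impurity costs one start. So Wednesday's 8.0 mM less 1.7 mM leaves 6.30 mM, the live charge, pre-initiator minus impurity, and Friday's 12 mM less 1.7 mM leaves 10.3 mM. With the whole charge in chains, my reckoning gives lengths of 127 for Wednesday's and 77.7 for Friday's.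

The midnight run shows a lag (induction period): monomer in chains reads 0.6% at 2.50 min, close to the scatter of 0.5 percentage points. It also shows the rule's border. The slope of the logarithm of free monomer follows the growing ends, and it reads 0.0507 min⁻¹ from 8.00 min to 10.0 min, then 0.0810 min⁻¹ up to 15.0 min, a ratio of 1.60. In the midnight run, then, ends were still being added when monomer in chains read 47.0%, so I take both lengths as low estimates. I expect Wednesday's to be longer, since its live charge is smaller.

The forecast also names Wednesday's, with 112 and 77, “counting impurity-killed ones as dead chains”. Its Wednesday's figure lies below my estimate, and its Friday's figure is about equal to mine.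

The simulation gives Wednesday's as longer, with 167 against 123.

    initiator + impurity → spent initiator (k = 2900 L mol⁻¹ min⁻¹)
    free monomer + initiator → living end + monomer in chains (k = 0.300 L mol⁻¹ min⁻¹)
    pre-initiator → initiator (k = 0.0910 min⁻¹)
    free monomer + living end → monomer in chains + living end, rate k4*[living end]*[free monomer] (k = 28.0 L mol⁻¹ min⁻¹)

Both lengths stand above my estimates. At the end of Wednesday's, spent initiator stands at 1.70 mM, while 4.64 mM of living end, 1.45 mM of initiator and 0.210 mM of pre-initiator sum to 6.30 mM, the live charge of 6.30 mM; the living ends are 73.7% of it. The neighbour is Friday's with 0.20 M of free monomer, and its live charge stays 10.3 mM, which gives an estimate of 18.5. There 5.57 mM remains initiator, the living ends are 4.41 mM, or 42.8% of the live charge, and the length is 43.2.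

(The data are simulated on assumed constants, and the scatter is random.)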